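## Retrosynthetic overview
1. The target comes from its tetra-MOM ether; the last step is only an acid methanolysis.
2. Key disconnection C3–C4: the ring A formyl carbon is turned into an acyl anion equivalent (Breslow intermediate of a chiral triazolylidene). It adds to the C3 aldehyde of a racemising dialdehyde, which closes ring C and sets C2 and C3 in one step (dynamic kinetic resolution).
3. The dialdehyde comes from the O1–C2 ether bond (Mitsunobu of a ring A salicylaldehyde with a ring B mandelate), followed by LiAlH4 reduction and double oxidation.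
4. The ring A piece comes from 2,4,6-trihydroxybenzaldehyde (bis-MOM, O-prenylation, para-Claisen–Cope puts prenyl at C6). The ring B piece comes from resorcinol (two directed lithiations: geranyl bromide, then ethyl glyoxylate).
5. Ring order: rings A and B are bought as aromatics; ring C is the only ring formed (step 10).

Assumption: one antipode of the triazolium salt is taken to give (2R,3R) by analogy with related chromanone-forming cyclisations, and the route is written for it; both antipodes are sold.

Abbreviations: MOM = CH2OCH3; prenyl = 3-methylbut-2-en-1-yl; geranyl = (2E)-3,7-dimethylocta-2,6-dien-1-yl. Compounds 16–19 are racemic and drawn without a stereo label.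

## Route

**Step 1**
Reactants: 1 2,4,6-trihydroxybenzaldehyde; 2 chloromethyl methyl ether (MOMCl)
Product: 3 2-hydroxy-4,6-bis(methoxymethoxy)benzaldehyde
Conditions: MOMCl (2.1 equiv), K2CO3, acetone, 0 °C to rt
Reagents that add atoms: MOMCl (2), COCCl
Why: Williamson-type O-alkylation (MOM protection), in which the para hydroxyl and one of the two equivalent ortho hydroxyls react while the last hydroxyl is held in a strong hydrogen bond to the formyl oxygen and stays free at two equivalents of 2; no stereocentre is formed.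

**Step 2**
Reactants: 3 2-hydroxy-4,6-bis(methoxymethoxy)benzaldehyde; 4 prenyl bromide
Product: 5 2,4-bis(methoxymethoxy)-6-(prenyloxy)benzaldehyde
Conditions: prenyl bromide (1.3 equiv), K2CO3, DMF, 40 °C
Reagents that add atoms: prenyl bromide (4), CC(C)=CCBr
Why: Williamson ether synthesis, in which the chelated phenol is deprotonated in warm DMF and attacks the primary allylic bromide at oxygen (SN2), while the MOM ethers and the aldehyde are inert.

**Step 3**
Reactants: 5 2,4-bis(methoxymethoxy)-6-(prenyloxy)benzaldehyde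
Product: 8 6-hydroxy-2,4-bis(methoxymethoxy)-3-prenylbenzaldehyde, via ortho-dienone 6 (not isolated), via para-dienone 7 (not isolated)
Conditions: PhNEt2, 200 °C, 3 h, Ar
Reagents that add atoms: none
Why: Aromatic Claisen rearrangement followed by Cope rearrangement (para-Claisen–Cope), in which the first [3,3] shift puts a crowded 1,1-dimethylallyl group on the only free ortho carbon (6), the second [3,3] shift delivers it as a linear prenyl group to the para carbon between the two OMOM groups (7), and tautomerisation gives the phenol, so the 6-prenyl pattern is fixed and exactly the oxygen that becomes O1 is freed, a sequence known for the corresponding acetophenone.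

**Step 4**
Reactants: 9 resorcinol; 2 chloromethyl methyl ether (MOMCl)
Product: 10 1,3-bis(methoxymethoxy)benzene
Conditions: NaH (2.4 equiv), MOMCl (2.4 equiv), DMF, 0 °C to rt
Reagents that add atoms: MOMCl (2), COCCl
Why: MOM protection by Williamson-type alkylation of the bis-phenoxide, which also installs the directing groups for both later lithiations.

**Step 5**
Reactants: 10 1,3-bis(methoxymethoxy)benzene; 11 geranyl bromide
Product: 13 2-geranyl-1,3-bis(methoxymethoxy)benzene, via 2-lithio arene 12 (not isolated)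
Conditions: n-BuLi (1.1 equiv), THF, 0 °C to rt; then 11, −78 °C to rt
Reagents that add atoms: geranyl bromide (11), CC(C)=CCC/C(C)=C/CBr
Why: Directed ortho-metalation, in which the C–H flanked by two OMOM groups is the most acidic and doubly coordinated site and the aryllithium displaces the primary allylic bromide (SN2) with the E alkene retained.

**Step 6**
Reactants: 13 2-geranyl-1,3-bis(methoxymethoxy)benzene; 14 ethyl glyoxylate
Product: 16 ethyl (±)-2-[3-geranyl-2,4-bis(methoxymethoxy)phenyl]-2-hydroxyacetate, via aryllithium 15 (not isolated)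
Conditions: n-BuLi (1.15 equiv), TMEDA, THF, −10 °C, 1 h; then freshly cracked 14, −78 °C; AcOH quench
Reagents that add atoms: ethyl glyoxylate (14), CCOC(=O)C=O
Why: Directed ortho-metalation then 1,2-addition, in which the two remaining OMOM-flanked ring positions are equivalent, coordination of n-BuLi·TMEDA to OMOM favours ring over benzylic-allylic deprotonation, and the aryllithium adds to the aldehyde rather than the ester of 14 at −78 °C; the new stereocentre is formed racemic on purpose because it is made labile and reset in step 10.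

**Step 7**
Reactants: 8 6-hydroxy-2,4-bis(methoxymethoxy)-3-prenylbenzaldehyde; 16 ethyl (±)-2-[3-geranyl-2,4-bis(methoxymethoxy)phenyl]-2-hydroxyacetate
Product: 17 ethyl (±)-2-[2-formyl-3,5-bis(methoxymethoxy)-4-prenylphenoxy]-2-[3-geranyl-2,4-bis(methoxymethoxy)phenyl]acetate
Conditions: PPh3, DIAD, toluene, 0 °C to rt
Reagents that add atoms: none
Why: Mitsunobu etherification, in which the ortho-formyl phenol is acidic enough to protonate the betaine and the α-hydroxy ester is displaced by SN2 because the ester disfavours ionisation, so the O1–C2 bond forms on the only free ring A oxygen (racemic).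

**Step 8**
Reactants: 17 ethyl (±)-2-[2-formyl-3,5-bis(methoxymethoxy)-4-prenylphenoxy]-2-[3-geranyl-2,4-bis(methoxymethoxy)phenyl]acetate
Product: 18 (±)-2-[2-(hydroxymethyl)-3,5-bis(methoxymethoxy)-4-prenylphenoxy]-2-[3-geranyl-2,4-bis(methoxymethoxy)phenyl]ethanol
Conditions: LiAlH4 (1.5 equiv), THF, 0 °C; Na2SO4·10H2O quench
Reagents that add atoms: none
Why: Hydride reduction, which takes ester and aldehyde together to the diol and so avoids any ester-versus-aldehyde selectivity problem, while MOM ethers, the aryl ether and the trisubstituted alkenes are inert.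

**Step 9**
Reactants: 18 (±)-2-[2-(hydroxymethyl)-3,5-bis(methoxymethoxy)-4-prenylphenoxy]-2-[3-geranyl-2,4-bis(methoxymethoxy)phenyl]ethanol
Product: 19 (±)-6-{1-[3-geranyl-2,4-bis(methoxymethoxy)phenyl]-2-oxoethoxy}-2,4-bis(methoxymethoxy)-3-prenylbenzaldehyde
Conditions: nPr4NRuO4 (10 mol %), N-methylmorpholine N-oxide (3.5 equiv), 4 Å MS, CH2Cl2, rt; short silica plug, used at once
Reagents that add atoms: none
Why: Ley–Griffith oxidation, whose anhydrous non-acidic medium stops both primary alcohols at the aldehyde, spares the acid-sensitive electron-rich benzylic alcohol, the MOM groups and the alkenes, and gives the dialdehyde rather than a lactone because the competing lactol would be seven-membered.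

**Step 10**
Reactants: 19 (±)-6-{1-[3-geranyl-2,4-bis(methoxymethoxy)phenyl]-2-oxoethoxy}-2,4-bis(methoxymethoxy)-3-prenylbenzaldehyde
Product: 21 (2R,3R)-2-[3-geranyl-2,4-bis(methoxymethoxy)phenyl]-3-hydroxy-5,7-bis(methoxymethoxy)-6-prenylchroman-4-one, via Breslow intermediate 20 (not isolated)
Conditions: cis-2-(pentafluorophenyl)-5a,10b-dihydro-4H,6H-indeno[2,1-b][1,2,4]triazolo[4,3-d][1,4]oxazin-2-ium tetrafluoroborate (15 mol %; the enantiomer that gives (2R,3R)-21), iPr2NEt (0.5 equiv), 4 Å MS, toluene, 25 °C, Ar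
Reagents that add atoms: none
Why: Proposed new method: an asymmetric intramolecular aldehyde–aldehyde crossed benzoin run as a dynamic kinetic resolution, in which the triazolylidene adds reversibly to both formyl groups but the ring A adduct (favoured by its ortho-alkoxy groups, whereas the α-branched aliphatic adduct is slow to deprotonate) goes on to Breslow intermediate 20, whose polarity-reversed C4 attacks the more electrophilic C3 aldehyde through a six-membered hydrogen-bonded transition state; because C2–H of 19 (α-aryl, α-aryloxy aldehyde) is epimerised quickly by iPr2NEt, the chiral catalyst draws the whole racemate through the matched (2R) epimer, fixes C3 as R by face selection at the aldehyde and places the aryl group equatorial and trans to the new hydroxyl, while conjugation of the new ketone with electron-rich ring A makes the 3-hydroxy-4-one the thermodynamic ketol; the closest known reaction types are the enantioselective aldehyde–ketone benzoin cyclisation to 3-hydroxychroman-4-ones and the benzoin-based dynamic kinetic resolution of racemisable α-stereogenic carbonyl compounds.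

**Step 11**
Reactants: 21 (2R,3R)-2-[3-geranyl-2,4-bis(methoxymethoxy)phenyl]-3-hydroxy-5,7-bis(methoxymethoxy)-6-prenylchroman-4-one
Product: 22 (2R,3R)-2-(3-geranyl-2,4-dihydroxyphenyl)-3,5,7-trihydroxy-6-prenylchroman-4-one (CNP0166115.1)
Conditions: HCl (1.25 M in MeOH), 40 °C, monitored closely
Reagents that add atoms: none
Why: Acid-catalysed acetal exchange (MOM cleavage), under conditions routinely used for prenylated flavonoids and mild enough that the ortho-prenyl and ortho-geranyl phenols do not cyclise to chromans, the C2–O1 bond does not ionise and C3 is not enolised, so the trans (2R,3R) configuration, also the thermodynamic one, is kept.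

## Compound list
1 | 2,4,6-trihydroxybenzaldehyde | O=Cc1c(O)cc(O)cc1O | starting material
2 | chloromethyl methyl ether (MOMCl) | COCCl | starting material
3 | 2-hydroxy-4,6-bis(methoxymethoxy)benzaldehyde | O=Cc1c(O)cc(OCOC)cc1OCOC | intermediate
4 | prenyl bromide (1-bromo-3-methylbut-2-ene) | CC(C)=CCBr | starting material
5 | 2,4-bis(methoxymethoxy)-6-(prenyloxy)benzaldehyde | O=Cc1c(OCC=C(C)C)cc(OCOC)cc1OCOC | intermediate
6 | ortho-dienone: 5-(2-methylbut-3-en-2-yl)-2,4-bis(methoxymethoxy)-6-oxocyclohexa-1,3-diene-1-carbaldehyde (racemic) | O=CC1=C(OCOC)C=C(OCOC)C(C(C)(C)C=C)C1=O | intermediate (not isolated)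
7 | para-dienone: 2,4-bis(methoxymethoxy)-6-oxo-3-prenylcyclohexa-1,4-diene-1-carbaldehyde (racemic) | O=CC1=C(OCOC)C(CC=C(C)C)C(OCOC)=CC1=O | intermediate (not isolated)
8 | 6-hydroxy-2,4-bis(methoxymethoxy)-3-prenylbenzaldehyde | O=Cc1c(O)cc(OCOC)c(CC=C(C)C)c1OCOC | intermediate
9 | resorcinol | Oc1cccc(O)c1 | starting material
10 | 1,3-bis(methoxymethoxy)benzene | COCOc1cccc(OCOC)c1 | intermediate
11 | geranyl bromide | CC(C)=CCC/C(C)=C/CBr | starting material
12 | 2,6-bis(methoxymethoxy)phenyllithium | [Li]c1c(OCOC)cccc1OCOC | intermediate (not isolated)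
13 | 2-geranyl-1,3-bis(methoxymethoxy)benzene | CC(C)=CCC/C(C)=C/Cc1c(OCOC)cccc1OCOC | intermediate
14 | ethyl glyoxylate | CCOC(=O)C=O | starting material
15 | 3-geranyl-2,4-bis(methoxymethoxy)phenyllithium | CC(C)=CCC/C(C)=C/Cc1c(OCOC)ccc([Li])c1OCOC | intermediate (not isolated)
16 | ethyl (±)-2-[3-geranyl-2,4-bis(methoxymethoxy)phenyl]-2-hydroxyacetate | CC(C)=CCC/C(C)=C/Cc1c(OCOC)ccc(C(O)C(=O)OCC)c1OCOC | intermediate
17 | ethyl (±)-2-[2-formyl-3,5-bis(methoxymethoxy)-4-prenylphenoxy]-2-[3-geranyl-2,4-bis(methoxymethoxy)phenyl]acetate | CC(C)=CCC/C(C)=C/Cc1c(OCOC)ccc(C(Oc2cc(OCOC)c(CC=C(C)C)c(OCOC)c2C=O)C(=O)OCC)c1OCOC | intermediate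
18 | (±)-2-[2-(hydroxymethyl)-3,5-bis(methoxymethoxy)-4-prenylphenoxy]-2-[3-geranyl-2,4-bis(methoxymethoxy)phenyl]ethanol | CC(C)=CCC/C(C)=C/Cc1c(OCOC)ccc(C(CO)Oc2cc(OCOC)c(CC=C(C)C)c(OCOC)c2CO)c1OCOC | intermediate
19 | (±)-6-{1-[3-geranyl-2,4-bis(methoxymethoxy)phenyl]-2-oxoethoxy}-2,4-bis(methoxymethoxy)-3-prenylbenzaldehyde (C2 labile) | CC(C)=CCC/C(C)=C/Cc1c(OCOC)ccc(C(C=O)Oc2cc(OCOC)c(CC=C(C)C)c(OCOC)c2C=O)c1OCOC | intermediate
20 | Breslow intermediate: enaminol from the ring A formyl carbon of 19 and the cis-fused triazolylidene (hand of the carbene not drawn; C2 still epimerising) | CC(C)=CCC/C(C)=C/Cc1c(OCOC)ccc(C(C=O)Oc2cc(OCOC)c(CC=C(C)C)c(OCOC)c2C(O)=C2N(c3c(F)c(F)c(F)c(F)c3F)N=C3COC4Cc5ccccc5C4N23)c1OCOC | intermediate (not isolated)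
21 | (2R,3R)-2-[3-geranyl-2,4-bis(methoxymethoxy)phenyl]-3-hydroxy-5,7-bis(methoxymethoxy)-6-prenylchroman-4-one | CC(C)=CCC/C(C)=C/Cc1c(OCOC)ccc([C@H]2Oc3cc(OCOC)c(CC=C(C)C)c(OCOC)c3C(=O)[C@@H]2O)c1OCOC | intermediate
22 | (2R,3R)-2-(3-geranyl-2,4-dihydroxyphenyl)-3,5,7-trihydroxy-6-prenylchroman-4-one | CC(C)=CCC/C(C)=C/Cc1c(O)ccc([C@H]2Oc3cc(O)c(CC=C(C)C)c(O)c3C(=O)[C@@H]2O)c1O | target

## Step count
- Total steps: 11 (ring A piece 3, ring B piece 3, after union 5).
- Longest linear sequence: 8 (steps 4 to 11).

## Three steps most likely to fail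

**Step 10.**
- The carbene may instead engage the aliphatic aldehyde. Its Breslow intermediate could expel the ring A aryloxide (internal redox to an aryl arylacetate) or give the regioisomeric ketol.
- The C2 enolate could also close onto the ring A aldehyde in a five-membered aldol.
- Selectivity is unproven for this substrate.

The fallback replaces catalyst control by substrate control and the carbene by a ketyl. It sets out from 13 and comes back at 21. Aryllithium 15, made as in step 6, is quenched with diethyl oxalate to give the keto ester ethyl 2-[3-geranyl-2,4-bis(methoxymethoxy)phenyl]-2-oxoacetate F1. Transfer hydrogenation with RuCl(p-cymene)[threo-TsNCH(Ph)CH(Ph)NH2] in HCO2H/Et3N (ligand antipode chosen to give the S alcohol) affords the (S)-hydroxy ester F2. Mitsunobu coupling with 8 inverts this centre to the (R)-aryloxy ester F3, and LiAlH4 gives the (R)-diol F4. Base-free oxidation with Dess–Martin periodinane at 0 °C gives the (R)-dialdehyde F5, which is used at once. SmI2 (2.2 equiv) with t-BuOH in THF at −78 °C forms the ring A ketyl, again a polarity-reversed C4, which adds to the C3 aldehyde under neutral conditions. This gives the samarium-chelated 3,4-cis, 2,3-trans (2R,3S,4S)-flavan-3,4-diol F6. 2-Iodoxybenzoic acid (1.1 equiv, DMSO, rt), which does not cleave diols, oxidises only the electron-rich benzylic C4 carbinol to 21.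

**Step 6.**
- n-BuLi may remove the doubly activated ArCH2–CH= proton instead of the ring proton.
- Ethyl glyoxylate may be delivered partly as polymer.

The fallback replaces deprotonation by halogen–lithium exchange. It sets out from 10 and comes back at 15. NBS in MeCN brominates 10 para to one OMOM group to give 1-bromo-2,4-bis(methoxymethoxy)benzene F7. LiN(iPr)2 at −78 °C removes the proton between the two OMOM groups, and 11 alkylates that site to give 1-bromo-3-geranyl-2,4-bis(methoxymethoxy)benzene F8. n-BuLi at −78 °C then exchanges bromine for lithium within minutes, faster than any benzylic deprotonation, and gives 15, which is carried on as in step 6.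

**Step 9.**
- The 2,4,6-trioxygenated benzylic alcohol of 18 ionises easily.
- The double oxidation must deliver a labile α-aryl-α-aryloxy aldehyde.

The fallback never reduces the ring A aldehyde. It sets out from 13 and comes back at 19. Aryllithium 15 is added to commercial (tert-butyldimethylsilyloxy)acetaldehyde to give 2-(tert-butyldimethylsilyloxy)-1-[3-geranyl-2,4-bis(methoxymethoxy)phenyl]ethanol F9. Mitsunobu coupling with 8 gives the aryl ether F10, with its formyl group intact. Bu4NF releases the primary alcohol F11, and a single Dess–Martin oxidation gives 19.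

## Further compounds
F1 | step 10 | ethyl 2-[3-geranyl-2,4-bis(methoxymethoxy)phenyl]-2-oxoacetate | CC(C)=CCC/C(C)=C/Cc1c(OCOC)ccc(C(=O)C(=O)OCC)c1OCOC
F2 | step 10 | ethyl (S)-2-[3-geranyl-2,4-bis(methoxymethoxy)phenyl]-2-hydroxyacetate | CC(C)=CCC/C(C)=C/Cc1c(OCOC)ccc([C@H](O)C(=O)OCC)c1OCOC
F3 | step 10 | ethyl (R)-2-[2-formyl-3,5-bis(methoxymethoxy)-4-prenylphenoxy]-2-[3-geranyl-2,4-bis(methoxymethoxy)phenyl]acetate | CC(C)=CCC/C(C)=C/Cc1c(OCOC)ccc([C@@H](Oc2cc(OCOC)c(CC=C(C)C)c(OCOC)c2C=O)C(=O)OCC)c1OCOC
F4 | step 10 | (R)-2-[2-(hydroxymethyl)-3,5-bis(methoxymethoxy)-4-prenylphenoxy]-2-[3-geranyl-2,4-bis(methoxymethoxy)phenyl]ethanol | CC(C)=CCC/C(C)=C/Cc1c(OCOC)ccc([C@@H](Oc2cc(OCOC)c(CC=C(C)C)c(OCOC)c2CO)CO)c1OCOC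
F5 | step 10 | (R)-6-{1-[3-geranyl-2,4-bis(methoxymethoxy)phenyl]-2-oxoethoxy}-2,4-bis(methoxymethoxy)-3-prenylbenzaldehyde | CC(C)=CCC/C(C)=C/Cc1c(OCOC)ccc([C@@H](Oc2cc(OCOC)c(CC=C(C)C)c(OCOC)c2C=O)C=O)c1OCOC
F6 | step 10 | (2R,3S,4S)-2-[3-geranyl-2,4-bis(methoxymethoxy)phenyl]-5,7-bis(methoxymethoxy)-6-prenylchromane-3,4-diol | CC(C)=CCC/C(C)=C/Cc1c(OCOC)ccc([C@H]2Oc3cc(OCOC)c(CC=C(C)C)c(OCOC)c3[C@H](O)[C@@H]2O)c1OCOC
F7 | step 6 | 1-bromo-2,4-bis(methoxymethoxy)benzene | COCOc1ccc(Br)c(OCOC)c1
F8 | step 6 | 1-bromo-3-geranyl-2,4-bis(methoxymethoxy)benzene | CC(C)=CCC/C(C)=C/Cc1c(OCOC)ccc(Br)c1OCOC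
F9 | step 9 | (±)-2-(tert-butyldimethylsilyloxy)-1-[3-geranyl-2,4-bis(methoxymethoxy)phenyl]ethanol | CC(C)=CCC/C(C)=C/Cc1c(OCOC)ccc(C(O)CO[Si](C)(C)C(C)(C)C)c1OCOC
F10 | step 9 | (±)-6-{2-(tert-butyldimethylsilyloxy)-1-[3-geranyl-2,4-bis(methoxymethoxy)phenyl]ethoxy}-2,4-bis(methoxymethoxy)-3-prenylbenzaldehyde | CC(C)=CCC/C(C)=C/Cc1c(OCOC)ccc(C(CO[Si](C)(C)C(C)(C)C)Oc2cc(OCOC)c(CC=C(C)C)c(OCOC)c2C=O)c1OCOC
F11 | step 9 | (±)-6-{1-[3-geranyl-2,4-bis(methoxymethoxy)phenyl]-2-hydroxyethoxy}-2,4-bis(methoxymethoxy)-3-prenylbenzaldehyde | CC(C)=CCC/C(C)=C/Cc1c(OCOC)ccc(C(CO)Oc2cc(OCOC)c(CC=C(C)C)c(OCOC)c2C=O)c1OCOC
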